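**Strategy.** Everything rests on disconnecting the C3–C4 bond of the cyclohexadienone ring (C3 = enol carbon beside the benzoyl-bearing C2; C4 = carbon carrying the cyclopentylmethyl group). The key step is a Dieckmann condensation of the ketone enolate at C4 onto an isoxazole-4-carboxylate. It exploits the 1,3-relationship of the benzoyl C=O and ring C1=O across C2, stored as a 3-phenylisoxazole so that C2 cannot enolise and the C3 ester stays electrophilic. One operation closes the six-membered ring and completes the carbon skeleton. The precursor is an isoxazole methyl ester with a gem-diprenyl keto side chain, assembled from a limonene-derived cis-fused lactone and 5-methyl-3-phenylisoxazole-4-carboxylic acid; N–O cleavage then unveils the triketone.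

Key step: step 10

Remark on the chemistry: the six-membered ring is numbered C1 (C=O between the benzoyl-bearing C2 and the diprenyl carbon C6), C3, C4 (carries the side chain), C5. The δ-hydroxy ketones 16, 17 and 18 are drawn open-chain although they may equilibrate with cyclic hemiketals. Compounds 16 and 17 are taken as mixtures of epimers at the prenyl-bearing methine, which becomes a non-stereogenic quaternary carbon in 18.

**Step 1**
Reactants: 1 (S)-(−)-limonene
Product: 3 (3S)-6-oxo-3-(prop-1-en-2-yl)heptanal, via limonene secondary ozonide 2 (not isolated)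
Conditions: O3 (1.0 equiv), CH2Cl2, −78 °C; then Me2S, −78 °C to rt
Reagents that add atoms: ozone, O=[O+][O-]
Why: Ozonolysis with reductive work-up; the trisubstituted ring alkene is more electron-rich than the 1,1-disubstituted isopropenyl group, so one equivalent of ozone should cleave it selectively, and the stereocenter is untouched.

**Step 2**
Reactants: 3 (3S)-6-oxo-3-(prop-1-en-2-yl)heptanal
Product: 4 (5R)-2-methyl-5-(prop-1-en-2-yl)cyclopent-1-ene-1-carbaldehyde
Conditions: piperidine (0.2 equiv), AcOH (0.2 equiv), toluene, 80 °C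
Reagents that add atoms: none
Why: Amine-catalysed intramolecular aldol condensation of the aldehyde α-carbon onto the methyl ketone and dehydration gives the conjugated cyclopentene carbaldehyde; the stereocenter is β to the aldehyde in 3 and is retained.

**Step 3**
Reactants: 4 (5R)-2-methyl-5-(prop-1-en-2-yl)cyclopent-1-ene-1-carbaldehyde
Product: 5 (1R,2R,5S)-5-methyl-2-(prop-1-en-2-yl)-6-oxabicyclo[3.1.0]hexane-1-carbaldehyde (epoxide oxygen trans to isopropenyl)
Conditions: 30% aq. H2O2, NaOH (0.3 equiv), MeOH, 0 °C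
Reagents that add atoms: hydrogen peroxide, OO
Why: Weitz–Scheffer nucleophilic epoxidation attacks only the enal, and closure of the hydroperoxide enolate should occur on the face away from the adjacent isopropenyl group, which sets both epoxide carbons.

**Step 4**
Reactants: 5 (1R,2R,5S)-5-methyl-2-(prop-1-en-2-yl)-6-oxabicyclo[3.1.0]hexane-1-carbaldehyde; 6 methyl (triphenylphosphoranylidene)acetate
Product: 7 methyl (2E)-3-[(1R,2R,5S)-5-methyl-2-(prop-1-en-2-yl)-6-oxabicyclo[3.1.0]hexan-1-yl]prop-2-enoate
Conditions: toluene, 70 °C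
Reagents that add atoms: none
Why: Wittig olefination with a stabilised ylide should give the (E)-enoate, and the aldehyde has no α-hydrogen, so nothing can epimerise.

**Step 5**
Reactants: 7 methyl (2E)-3-[(1R,2R,5S)-5-methyl-2-(prop-1-en-2-yl)-6-oxabicyclo[3.1.0]hexan-1-yl]prop-2-enoate
Product: 8 methyl (2E)-3-[(1R,2S,5S)-2-hydroxy-2-methyl-5-(prop-1-en-2-yl)cyclopentyl]prop-2-enoate
Conditions: Pd2(dba)3·CHCl3 (2.5 mol%), n-Bu3P (10 mol%), HCO2H (5 equiv), Et3N (2 equiv), 1,4-dioxane, rt
Reagents that add atoms: none
Why: Palladium-catalysed formate hydrogenolysis of an (E)-alkenyl epoxide (Tsuji–Trost-type ionisation); zerovalent palladium opens the allylic C–O bond with inversion and passes hydride to the same ring carbon from its own face, so hydrogen should enter anti to the former epoxide oxygen and the side chain ends cis to the tertiary OH and trans to isopropenyl.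

**Step 6**
Reactants: 8 methyl (2E)-3-[(1R,2S,5S)-2-hydroxy-2-methyl-5-(prop-1-en-2-yl)cyclopentyl]prop-2-enoate
Product: 10 (4aR,5S,7aS)-7a-methyl-5-(prop-1-en-2-yl)-4,4a,5,6,7,7a-hexahydrocyclopenta[b]pyran-2(3H)-one, via saturated hydroxy ester 9 (not isolated)
Conditions: Mg (10 equiv), MeOH, 0 °C to rt; then PPTS (0.1 equiv), toluene, 80 °C
Reagents that add atoms: none
Why: Dissolving-metal conjugate reduction with magnesium in methanol saturates only the enoate C=C, and the cis-disposed tertiary OH and ester chain then lactonise under mild acid to the cis-fused δ-lactone.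

**Step 7**
Reactants: 11 5-methyl-3-phenyl-1,2-oxazole-4-carboxylic acid; 12 1-bromo-3-methylbut-2-ene (prenyl bromide)
Product: 14 5-(4-methylpent-3-en-1-yl)-3-phenyl-1,2-oxazole-4-carboxylic acid, via dilithio dianion 13 (not isolated)
Conditions: LiN(i-Pr)2 (LDA, 2.1 equiv), THF, −78 °C; then 12 (1.05 equiv), −78 to −40 °C; 1 M HCl to pH 3
Reagents that add atoms: none
Why: Lateral metalation, in which the lithium carboxylate directs the second deprotonation to the adjacent C-5 methyl group, followed by SN2 alkylation of the carbanion at the primary carbon of the allylic bromide; irreversible deprotonation at low temperature should stop the reaction at monoalkylation.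

**Step 8**
Reactants: 14 5-(4-methylpent-3-en-1-yl)-3-phenyl-1,2-oxazole-4-carboxylic acid; 10 (4aR,5S,7aS)-7a-methyl-5-(prop-1-en-2-yl)-4,4a,5,6,7,7a-hexahydrocyclopenta[b]pyran-2(3H)-one
Product: 17 methyl 5-{8-[(1R,2S,5S)-2-hydroxy-2-methyl-5-(prop-1-en-2-yl)cyclopentyl]-2-methyl-6-oxooct-2-en-5-yl}-3-phenyl-1,2-oxazole-4-carboxylate, via dilithio dianion 15 (not isolated), via keto acid 16 (not isolated)
Conditions: 14 (1.5 equiv), LiN(i-Pr)2 (LDA, 3.1 equiv), THF, −78 °C; then 10, −78 to −30 °C; 1 M HCl to pH 3, extraction; then Me3SiCHN2 (2.0 equiv), toluene/MeOH (4:1), 0 °C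
Reagents that add atoms: (trimethylsilyl)diazomethane, C[Si](C)(C)C=[N+]=[N-]
Why: Lateral metalation at the C-5 side-chain CH2 and Claisen-type acylation by the lactone, whose lithium hemiketal alkoxide should block a second addition and release the δ-hydroxy ketone on work-up, followed by methylation of the crude carboxylic acid with Me3SiCHN2, which leaves the ketone and the tertiary alcohol alone and makes the separation from the excess of 14 simple; the new methine stereocenter is not controlled and need not be.

**Step 9**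
Reactants: 17 methyl 5-{8-[(1R,2S,5S)-2-hydroxy-2-methyl-5-(prop-1-en-2-yl)cyclopentyl]-2-methyl-6-oxooct-2-en-5-yl}-3-phenyl-1,2-oxazole-4-carboxylate; 12 1-bromo-3-methylbut-2-ene (prenyl bromide)
Product: 18 methyl 5-{8-[(1R,2S,5S)-2-hydroxy-2-methyl-5-(prop-1-en-2-yl)cyclopentyl]-2-methyl-5-(3-methylbut-2-en-1-yl)-6-oxooct-2-en-5-yl}-3-phenyl-1,2-oxazole-4-carboxylate
Conditions: 12 (1.5 equiv), Cs2CO3 (2.0 equiv), DMF, 0 °C to rt
Reagents that add atoms: none
Why: C-Alkylation of the methine activated by both the ketone and the ester-bearing isoxazole builds the quaternary carbon; the soft allylic bromide should favour carbon over oxygen, carbonate does not deprotonate the other ketone α-CH2 or the tertiary alcohol, and the methine stereocenter vanishes because the two prenyl groups are identical.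

**Step 10**
Reactants: 18 methyl 5-{8-[(1R,2S,5S)-2-hydroxy-2-methyl-5-(prop-1-en-2-yl)cyclopentyl]-2-methyl-5-(3-methylbut-2-en-1-yl)-6-oxooct-2-en-5-yl}-3-phenyl-1,2-oxazole-4-carboxylate
Product: 19 6-hydroxy-5-{[(1R,2S,5S)-2-hydroxy-2-methyl-5-(prop-1-en-2-yl)cyclopentyl]methyl}-7,7-bis(3-methylbut-2-en-1-yl)-3-phenyl-1,2-benzoxazol-4(7H)-one
Conditions: LiN(SiMe3)2 (LiHMDS, 3.2 equiv), THF, −78 to 0 °C; 1 M HCl work-up
Reagents that add atoms: none
Why: The base deprotonates the tertiary alcohol and then the only enolisable position, the CH2 between the ketone and the cyclopentylmethyl group; this lithium enolate adds through carbon to the methyl ester carbonyl on the neighbouring isoxazole carbon, methoxide is expelled, and deprotonation of the new 1,3-diketone makes the closure irreversible. The closest known reaction type is the Dieckmann (intramolecular Claisen) condensation of a ketone enolate with an ortho-disposed aryl ester, as in the closure of 2-(2-oxoalkyl)benzoates to naphthalene-1,3-diols. The six-membered ring closes in the 6-(enolendo)-exo-trig mode, with the isoxazole C4–C5 bond holding ester and side chain cis. No stereocenter is created, because the new ring carbon becomes part of an enol. The step needs an ester that stays electrophilic and acylation at carbon rather than oxygen: the isoxazole locks the future C2 as a non-enolisable sp2 carbon, and any enol lactone from O-acylation should be reopened by the released alkoxide and funnelled to the stabilised diketonate.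

**Step 11**
Reactants: 19 6-hydroxy-5-{[(1R,2S,5S)-2-hydroxy-2-methyl-5-(prop-1-en-2-yl)cyclopentyl]methyl}-7,7-bis(3-methylbut-2-en-1-yl)-3-phenyl-1,2-benzoxazol-4(7H)-one
Product: 21 Hypercalin B, via enaminone 20 (not isolated)
Conditions: Mo(CO)6 (1.2 equiv), MeCN/H2O (10:1), 80 °C; then 2 M aq. NaOH, 60 °C; 1 M HCl to pH 3
Reagents that add atoms: water, O
Why: Reductive N–O cleavage of the isoxazole by Mo(CO)6 gives the vinylogous primary amide, and alkaline addition–elimination at the amino(phenyl)methylidene carbon releases ammonia and the benzoyl enol; base is chosen because the triketone is protected as its enolate while the tertiary alcohol and prenyl groups are acid-sensitive.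

**Compound list**

1 | (S)-(−)-limonene | CC1=CC[C@H](CC1)C(C)=C | starting material
2 | limonene secondary ozonide (1,2,4-trioxolane across the ring alkene; bridgehead configuration undefined) | CC12CC[C@H](C(C)=C)CC(OO1)O2 | intermediate (not isolated)
3 | (3S)-6-oxo-3-(prop-1-en-2-yl)heptanal | C=C(C)[C@H](CC=O)CCC(C)=O | intermediate
4 | (5R)-2-methyl-5-(prop-1-en-2-yl)cyclopent-1-ene-1-carbaldehyde | C=C(C)[C@H]1CCC(C)=C1C=O | intermediate
5 | (1R,2R,5S)-5-methyl-2-(prop-1-en-2-yl)-6-oxabicyclo[3.1.0]hexane-1-carbaldehyde | C=C(C)[C@H]1CC[C@]2(C)O[C@]12C=O | intermediate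
6 | methyl (triphenylphosphoranylidene)acetate | COC(=O)C=P(c1ccccc1)(c1ccccc1)c1ccccc1 | starting material
7 | methyl (2E)-3-[(1R,2R,5S)-5-methyl-2-(prop-1-en-2-yl)-6-oxabicyclo[3.1.0]hexan-1-yl]prop-2-enoate | C=C(C)[C@H]1CC[C@]2(C)O[C@]12/C=C/C(=O)OC | intermediate
8 | methyl (2E)-3-[(1R,2S,5S)-2-hydroxy-2-methyl-5-(prop-1-en-2-yl)cyclopentyl]prop-2-enoate | C=C(C)[C@H]1CC[C@](C)(O)[C@@H]1/C=C/C(=O)OC | intermediate
9 | methyl 3-[(1R,2S,5S)-2-hydroxy-2-methyl-5-(prop-1-en-2-yl)cyclopentyl]propanoate | C=C(C)[C@H]1CC[C@](C)(O)[C@@H]1CCC(=O)OC | intermediate (not isolated)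
10 | (4aR,5S,7aS)-7a-methyl-5-(prop-1-en-2-yl)-4,4a,5,6,7,7a-hexahydrocyclopenta[b]pyran-2(3H)-one (cis-fused lactone) | C=C(C)[C@H]1CC[C@]2(C)OC(=O)CC[C@H]12 | intermediate
11 | 5-methyl-3-phenyl-1,2-oxazole-4-carboxylic acid | Cc1onc(-c2ccccc2)c1C(=O)O | starting material
12 | 1-bromo-3-methylbut-2-ene (prenyl bromide) | CC(C)=CCBr | starting material
13 | lithium 5-(lithiomethyl)-3-phenyl-1,2-oxazole-4-carboxylate | [Li]Cc1onc(-c2ccccc2)c1C(=O)O[Li] | intermediate (not isolated)
14 | 5-(4-methylpent-3-en-1-yl)-3-phenyl-1,2-oxazole-4-carboxylic acid | CC(C)=CCCc1onc(-c2ccccc2)c1C(=O)O | intermediate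
15 | lithium 5-(1-lithio-4-methylpent-3-en-1-yl)-3-phenyl-1,2-oxazole-4-carboxylate | [Li]C(CC=C(C)C)c1onc(-c2ccccc2)c1C(=O)O[Li] | intermediate (not isolated)
16 | 5-{8-[(1R,2S,5S)-2-hydroxy-2-methyl-5-(prop-1-en-2-yl)cyclopentyl]-2-methyl-6-oxooct-2-en-5-yl}-3-phenyl-1,2-oxazole-4-carboxylic acid (epimers at the prenyl-bearing carbon) | C=C(C)[C@H]1CC[C@](C)(O)[C@@H]1CCC(=O)C(CC=C(C)C)c1onc(-c2ccccc2)c1C(=O)O | intermediate (not isolated)
17 | methyl 5-{8-[(1R,2S,5S)-2-hydroxy-2-methyl-5-(prop-1-en-2-yl)cyclopentyl]-2-methyl-6-oxooct-2-en-5-yl}-3-phenyl-1,2-oxazole-4-carboxylate (epimers at the prenyl-bearing carbon) | C=C(C)[C@H]1CC[C@](C)(O)[C@@H]1CCC(=O)C(CC=C(C)C)c1onc(-c2ccccc2)c1C(=O)OC | intermediate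
18 | methyl 5-{8-[(1R,2S,5S)-2-hydroxy-2-methyl-5-(prop-1-en-2-yl)cyclopentyl]-2-methyl-5-(3-methylbut-2-en-1-yl)-6-oxooct-2-en-5-yl}-3-phenyl-1,2-oxazole-4-carboxylate | C=C(C)[C@H]1CC[C@](C)(O)[C@@H]1CCC(=O)C(CC=C(C)C)(CC=C(C)C)c1onc(-c2ccccc2)c1C(=O)OC | intermediate
19 | 6-hydroxy-5-{[(1R,2S,5S)-2-hydroxy-2-methyl-5-(prop-1-en-2-yl)cyclopentyl]methyl}-7,7-bis(3-methylbut-2-en-1-yl)-3-phenyl-1,2-benzoxazol-4(7H)-one | C=C(C)[C@H]1CC[C@](C)(O)[C@@H]1CC1=C(O)C(CC=C(C)C)(CC=C(C)C)c2onc(-c3ccccc3)c2C1=O | intermediate
20 | 2-[amino(phenyl)methylidene]-5-hydroxy-4-{[(1R,2S,5S)-2-hydroxy-2-methyl-5-(prop-1-en-2-yl)cyclopentyl]methyl}-6,6-bis(3-methylbut-2-en-1-yl)cyclohex-4-ene-1,3-dione (interconverting hydrogen-bonded forms) | C=C(C)[C@H]1CC[C@](C)(O)[C@@H]1CC1=C(O)C(CC=C(C)C)(CC=C(C)C)C(=O)C(=C(N)c2ccccc2)C1=O | intermediate (not isolated)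
21 | Hypercalin B, 2-benzoyl-3,5-dihydroxy-4-{[(1R,2S,5S)-2-hydroxy-2-methyl-5-(prop-1-en-2-yl)cyclopentyl]methyl}-6,6-bis(3-methylbut-2-en-1-yl)cyclohexa-2,4-dien-1-one | C=C(C)[C@H]1CC[C@](C)(O)[C@@H]1CC1=C(O)C(CC=C(C)C)(CC=C(C)C)C(=O)C(C(=O)c2ccccc2)=C1O | target

**Step count and risks**

Total step count: 11. Longest linear sequence: 10 steps (steps 1 to 6 and 8 to 11, from 1 to 21); step 7 prepares the second fragment from 11.

Steps most likely to fail:

- **Step 5.** Ionisation of the hindered, fully substituted alkenyl epoxide by zerovalent palladium may be slow, and the allyl intermediate may lose a β-hydrogen to give a dienol or take up hydride at the ester-bearing terminus. The fallback sets out from 5 and replaces the inversion logic by reductive cleavage under thermodynamic control. SmI2 (2.5 equiv, THF/MeOH, −78 °C) cleaves the Cα–O bond of the α,β-epoxy aldehyde to give (1R,2S,5S)-2-hydroxy-2-methyl-5-(prop-1-en-2-yl)cyclopentane-1-carbaldehyde F1. Its epimerisable formyl-bearing carbon should settle trans to isopropenyl and cis to the hydroxyl (Et3N, cat.). Wittig olefination of F1 with 6 (toluene, rt to 50 °C) then returns to the route at 8.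

- **Step 9.** The ambident enolate may be alkylated on oxygen, or its oxygen may attack the neighbouring methyl ester and close a fused pyranone before the quaternary carbon forms. The fallback sets out from 17 and replaces the SN2 alkylation by palladium π-allyl chemistry (Tsuji–Trost allylation): Pd(PPh3)4 (5 mol%) and methyl 3-methylbut-2-en-1-yl carbonate (1.5 equiv) in THF at 40 °C. Ionisation and loss of carbon dioxide release methoxide only as fast as the π-prenyl palladium complex forms, O-allylation is reversible under these conditions, and the hindered enolate should attack the unsubstituted terminus of the prenyl ligand. This way runs from 17 straight to 18 and makes no new compound (F0).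

- **Step 10.** The free tertiary alkoxide may add to the ketone and hold it as a hemiketal alkoxide, which suppresses enolisation, or it may trigger retro-Claisen fragmentation back to lactone 10. The fallback sets out from 18 and masks the alcohol. Et3SiOTf with 2,6-lutidine (CH2Cl2, −78 °C) gives the triethylsilyl ether of 18 F2. The same Dieckmann condensation (LiN(SiMe3)2, 2.2 equiv, THF, −78 to 0 °C) gives the triethylsilyl ether of 19 F3. HF·pyridine (THF, 0 °C) removes the silyl group from F3 and returns to the route at 19.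

**Further compounds**

F1 | step 5 | (1R,2S,5S)-2-hydroxy-2-methyl-5-(prop-1-en-2-yl)cyclopentane-1-carbaldehyde | C=C(C)[C@H]1CC[C@](C)(O)[C@@H]1C=O
F0 | step 9 | none | none
F2 | step 10 | triethylsilyl ether of 18 | C=C(C)[C@H]1CC[C@](C)(O[Si](CC)(CC)CC)[C@@H]1CCC(=O)C(CC=C(C)C)(CC=C(C)C)c1onc(-c2ccccc2)c1C(=O)OC
F3 | step 10 | triethylsilyl ether of 19 | C=C(C)[C@H]1CC[C@](C)(O[Si](CC)(CC)CC)[C@@H]1CC1=C(O)C(CC=C(C)C)(CC=C(C)C)c2onc(-c3ccccc3)c2C1=O
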